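**Retrosynthetic overview**
1. Target 27 is the C6 4-methoxybenzoate of an 8,9-epoxy-daucane-4,6-diol: ester (step 16) ← epoxide by C6-hydroxyl-directed epoxidation (step 15) ← diol 24 by C4-hydroxyl-directed reduction of ketol 23 (step 14).
2. The C8=C9 alkene of 23 comes from reductive allylic transposition of a C9 carbinol (20); that C9 oxygen and the C6 ketone are what remains of an 8-oxabicyclo[3.2.1]octenone whose C5–O bond is cut with SmI2.
3. Key disconnection: intramolecular (5+2) cycloaddition of 3-oxidopyrylium 14 with its tethered alkene, forming C9–C10 and C1–C5 in one operation, so that ring B (cycloheptane, oxygen-bridged) and ring A (cyclopentane) close together and the quaternary C1 is set.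
4. Enabling feature: in ring B the run C5–C6(O)–C7–C8–C9 is the five-carbon face of a 3-oxidopyrylium (C6 oxygen = oxido oxygen, C5 and C9 = termini), and C10=C1(CH3) is a 1,1-disubstituted alkene joined to C5 through C2–C3–C4, the other three atoms of ring A; the only stereocentre carried in, the C4 carbinol, directs the rest.
5. Ring order: temporary dioxolanone (steps 1–4, relaying the stereocentre of (R)-2-hydroxy-3-methylbutanoic acid), furan to pyranone (step 6), rings A and B together (step 8), epoxide last (step 15).

Key step: step 8

Remark (numbering): from compound 10 on, daucane-type numbering is used: C1 = methyl-bearing quaternary ring-fusion carbon, C2 and C3 = CH2 of ring A, C4 = carbinol carbon with the isopropyl group, C5 = other ring-fusion carbon, C6 = oxygenated carbon next to it, C7 = CH2, C8 = methyl-bearing carbon, C9 = its neighbour, C10 = CH2 between C9 and C1; ring A = cyclopentane, ring B = cycloheptane.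
Remark (assumption): lithiation of 3-methylfuran is taken to be unselective between its two α-positions, so plain furan is used and the C8 methyl is added after the cycloaddition (step 9).

**Route**

Step 1
Reactants: 1 (R)-2-hydroxy-3-methylbutanoic acid; 2 pivalaldehyde
Product: 3 (2R,5R)-2-tert-butyl-5-(propan-2-yl)-1,3-dioxolan-4-one (cis)
Conditions: TsOH·H2O (cat.), H2SO4 (cat.), pentane, reflux, Dean–Stark; recrystallisation
Reagents that add atoms: none
Why: Acid-catalysed acetalisation to a dioxolanone under water removal is reversible, so the acetal carbon is set under thermodynamic control cis to the isopropyl group (2R) and crystallisation removes the minor trans isomer.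

Step 2
Reactants: 4 4-bromo-2-methylbut-1-ene
Product: 5 4-iodo-2-methylbut-1-ene
Conditions: NaI, acetone, reflux
Reagents that add atoms: sodium iodide, [Na+].[I-]
Why: Finkelstein halide exchange, driven by precipitation of NaBr, gives the primary iodide needed for alkylation of a hindered enolate.

Step 3
Reactants: 3 (2R,5R)-2-tert-butyl-5-(propan-2-yl)-1,3-dioxolan-4-one; 5 4-iodo-2-methylbut-1-ene
Product: 7 (2R,5R)-2-tert-butyl-5-(3-methylbut-3-en-1-yl)-5-(propan-2-yl)-1,3-dioxolan-4-one, via lithium enolate 6 (not isolated)
Conditions: LiN(iPr)2, THF, −78 °C; then 5, DMPU, −78 to −40 °C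
Reagents that add atoms: none
Why: Enolate alkylation with self-regeneration of the stereocentre: the tert-butyl group on the acetal carbon shields one face, the iodide enters trans to it, and C5 of the dioxolanone (the future C4) is rebuilt as a quaternary centre with R configuration.

Step 4
Reactants: 7 the alkylated dioxolanone; 8 furan
Product: 10 (2R)-1-(furan-2-yl)-2-hydroxy-5-methyl-2-(propan-2-yl)hex-5-en-1-one, via 2-furyllithium 9 (not isolated)
Conditions: 8, n-BuLi, THF, 0 °C; then 7, −78 °C; aq. NH4Cl
Reagents that add atoms: none
Why: Acyl substitution on the lactone-type carbonyl by 2-furyllithium (from α-lithiation of furan): the tetrahedral lithium hemiketal persists at −78 °C, which prevents double addition, and collapses on quench with loss of pivalaldehyde to the tertiary α-hydroxy ketone without touching the stereocentre.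

Step 5
Reactants: 10 the furyl hydroxy ketone
Product: 11 (2R)-1-(furan-2-yl)-5-methyl-2-(propan-2-yl)hex-5-ene-1,2-diol (both C1 epimers)
Conditions: NaBH4, MeOH, 0 °C
Reagents that add atoms: none
Why: Borohydride reduction of the aryl ketone gives the furyl carbinol needed for ring expansion; its configuration is irrelevant because this carbon (C5) becomes planar in ylide 14.

Step 6
Reactants: 11 the furyl diol
Product: 12 6-hydroxy-2-[(3R)-3-hydroxy-2,6-dimethylhept-6-en-3-yl]-2H-pyran-3(6H)-one (diastereomer mixture at the two ring sp3 carbons)
Conditions: O2, visible light, 5,10,15,20-tetraphenylporphyrin (cat.), CH2Cl2, −78 °C; then Me2S, −78 °C to rt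
Reagents that add atoms: dioxygen, O=O
Why: Photooxygenation variant of the Achmatowicz rearrangement: singlet oxygen adds (4+2) to the furan far faster than it attacks the isolated 1,1-disubstituted alkene, Me2S reduces the endoperoxide to the cis-enedione, and the C5 hydroxyl closes the pyranone hemiacetal.

Step 7
Reactants: 12 the hydroxypyranone
Product: 13 6-acetoxy-2-[(3R)-3-hydroxy-2,6-dimethylhept-6-en-3-yl]-2H-pyran-3(6H)-one (diastereomer mixture)
Conditions: Ac2O, Et3N, 4-(dimethylamino)pyridine (DMAP, cat.), CH2Cl2, −20 °C
Reagents that add atoms: acetic anhydride, CC(=O)OC(C)=O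
Why: DMAP-catalysed acetylation takes only the hemiacetal hydroxyl, the tertiary C4 carbinol being too hindered, and installs the leaving group for ylide formation.

Step 8
Reactants: 13 the acetoxypyranone
Product: 15 (1R,4R,5S,9S)-5,9-epoxy-4-hydroxy-8-desmethyldauc-7-en-6-one (oxygen bridge C5–O–C9; C1 methyl anti to the bridge; isopropyl syn to it), via 3-oxidopyrylium ylide 14 (not isolated)
Conditions: 1,8-diazabicyclo[5.4.0]undec-7-ene (DBU), MeCN (0.01 M), rt to 60 °C
Reagents that add atoms: none
Why: DBU removes the C5 proton of 13 and acetate leaves from C9, giving the planar 3-oxidopyrylium 14, whose termini C5 and C9 add suprafacially to the tethered C1=C10 alkene in a thermal (5+2) dipolar cycloaddition; the closest known reaction type is the intramolecular 3-oxidopyrylium–alkene cycloaddition across a three-atom tether. Ring B is closed as an oxygen-bridged cycloheptenone (8-oxabicyclo[3.2.1]oct-3-en-2-one) by the two new bonds C9–C10 and C1–C5, and ring A is closed at the same time by the C1–C5 bond, the C2–C3–C4 tether spanning C5 and the internal alkene carbon (five-membered, tether exo). C5 and C9 are set together because both ylide termini bond on one face, and C1 is set by the geometry of the short tether, which must sit exo (syn to the oxygen bridge) and so leaves the methyl endo, anti to the bridge and trans to the future H5. The absolute sense of all three follows from C4: the tether leaves C4 roughly perpendicular to the pyrylium plane, the hydroxyl sits on the C6 side hydrogen-bonded to the oxido oxygen, and the isopropyl group takes the in-plane position eclipsing the ring oxygen, where it avoids allylic 1,3-strain with the C6 oxygen, so the alkene reaches the face that places the isopropyl group syn to the bridge. Regiochemistry (C1 to C5, C10 to C9) is enforced by tether length and the electron-rich 1,1-disubstituted alkene matches the electron-poor ylide, so the only selectivity the step needs is the facial one, secured by the C4 carbinol, whose full substitution also favours cyclisation over ylide dimerisation.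

Step 9
Reactants: 15 the bridged enone
Product: 16 (1R,4R,5S,8R,9S)-5,9-epoxy-4-hydroxydaucan-6-one
Conditions: Me2CuLi (from MeLi, CuI), Et2O, −78 to −20 °C; aq. NH4Cl
Reagents that add atoms: lithium dimethylcuprate (made in the flask from MeLi and CuI), [Li+].C[Cu-]C
Why: Cuprate conjugate addition to the bridged enone, expected from the exo face syn to the oxygen bridge, installs the C8 methyl and at the same time removes the enone, so that the following electron-transfer step can cleave only the C–O bond α to the ketone; the C8 configuration is erased in step 12.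

Step 10
Reactants: 16 the bridged methyl ketone
Product: 17 (1R,4R,5R,8R,9S)-4,9-dihydroxydaucan-6-one (trans ring fusion)
Conditions: SmI2, THF/MeOH, −78 °C
Reagents that add atoms: none
Why: SmI2 reduction of an α-alkoxy ketone: two-electron transfer to the C6 ketone expels the C5–O bond and opens the bridge, and the samarium enolate should be protonated at C5 on the face the oxygen has just left (methanol held by the C9 samarium alkoxide above that face), giving the trans ring fusion, which is also expected to be the hydrogen-bonded, thermodynamically preferred epimer.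

Step 11
Reactants: 17 the dihydroxy ketone
Product: 18 tris(trimethylsilyl) derivative of 17 (C4 and C9 silyl ethers; C6=C7 silyl enol ether; other centres unchanged)
Conditions: TMSOTf, Et3N, CH2Cl2, 0 °C
Reagents that add atoms: trimethylsilyl trifluoromethanesulfonate, C[Si](C)(C)OS(=O)(=O)C(F)(F)F
Why: Soft enolisation with a silyl triflate and an amine silylates both hydroxyls and should form the silyl enol ether towards C7 only, because the C5 hydrogen is buried between the quaternary C1 and C4 and a C5=C6 enol ether would suffer severe allylic strain.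

Step 12
Reactants: 18 the tris(trimethylsilyl) compound
Product: 20 (1R,4R,5R,9S)-4,9-dihydroxydauc-7-en-6-one, via bis(trimethylsilyl) enone 19 (not isolated)
Conditions: Pd(OAc)2 (1.1 equiv), MeCN, rt; then citric acid, MeOH, 0 °C
Reagents that add atoms: none
Why: Saegusa–Ito oxidation: the palladium enolate undergoes β-hydride elimination of the C8 hydrogen to give the C7=C8 enone (the C8 stereocentre disappears), and mild acidic methanolysis then frees the two hydroxyls.

Step 13
Reactants: 20 the γ-hydroxy enone
Product: 23 (1R,4R,5R)-4-hydroxydauc-8-en-6-one, via N-allyl sulfonylhydrazine 21 (not isolated), via allylic diazene 22 (not isolated)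
Conditions: 2-nitrobenzenesulfonylhydrazide, PPh3, diethyl azodicarboxylate (DEAD), THF, −30 °C; then rt
Reagents that add atoms: none
Why: Reductive 1,3-transposition of an allylic alcohol (Myers type): Mitsunobu displacement at C9 by the sulfonylhydrazide with inversion, loss of 2-nitrobenzenesulfinic acid to the allylic diazene and its retro-ene loss of N2 deliver hydrogen to C7 and move the double bond to C8=C9, the tertiary C4 hydroxyl being inert to Mitsunobu activation.

Step 14
Reactants: 23 the β,γ-unsaturated ketol
Product: 24 (1R,4R,5S,6S)-dauc-8-ene-4,6-diol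
Conditions: Me4NBH(OAc)3, MeCN/AcOH, −20 °C
Reagents that add atoms: none
Why: Evans–Saksena reduction: the C4 hydroxyl exchanges onto boron and delivers hydride intramolecularly to the face of the C6 carbonyl on which the C4–O bond lies, so the new C6 hydroxyl appears on the opposite face (6S, cis to H5, anti to the C1 methyl), and the mildly acidic medium leaves the β,γ-alkene unconjugated.

Step 15
Reactants: 24 the diol
Product: 25 (1R,4R,5S,6S,8R,9S)-8,9-epoxydaucane-4,6-diol
Conditions: VO(acac)2 (cat.), t-BuOOH, CH2Cl2, 0 °C
Reagents that add atoms: tert-butyl hydroperoxide, CC(C)(C)OO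
Why: Vanadium-catalysed hydroxyl-directed epoxidation of a homoallylic alcohol: the C6 vanadate ester delivers oxygen to the alkene face syn to the C6 hydroxyl, which is also the face remote from the angular C1 methyl, setting 8R and 9S.

Step 16
Reactants: 25 the epoxy diol; 26 4-methoxybenzoyl chloride
Product: 27 (1R,4R,5S,6S,8R,9S)-8,9-epoxy-4-hydroxydaucan-6-yl 4-methoxybenzoate (target)
Conditions: Et3N, DMAP (cat.), CH2Cl2, 0 °C to rt
Reagents that add atoms: none
Why: DMAP-catalysed acylation of the secondary C6 hydroxyl with the acid chloride; the tertiary C4 hydroxyl does not react and the epoxide tolerates the basic, non-acidic conditions.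

**Compound list**
1 | (R)-2-hydroxy-3-methylbutanoic acid | CC(C)[C@@H](O)C(=O)O | starting material
2 | pivalaldehyde (2,2-dimethylpropanal) | CC(C)(C)C=O | starting material
3 | (2R,5R)-2-tert-butyl-5-(propan-2-yl)-1,3-dioxolan-4-one (cis) | CC(C)[C@H]1O[C@@H](C(C)(C)C)OC1=O | intermediate
4 | 4-bromo-2-methylbut-1-ene | C=C(C)CCBr | starting material
5 | 4-iodo-2-methylbut-1-ene | C=C(C)CCI | intermediate
6 | lithium enolate of 3 (acetal stereocentre retained) | CC(C)C1=C([O-])O[C@H](C(C)(C)C)O1.[Li+] | intermediate
7 | (2R,5R)-2-tert-butyl-5-(3-methylbut-3-en-1-yl)-5-(propan-2-yl)-1,3-dioxolan-4-one (new chain trans to tert-butyl) | CC(C)[C@@]1(CCC(C)=C)O[C@@H](C(C)(C)C)OC1=O | intermediate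
8 | furan | c1ccoc1 | starting material
9 | 2-furyllithium | [Li]c1ccco1 | intermediate
10 | (2R)-1-(furan-2-yl)-2-hydroxy-5-methyl-2-(propan-2-yl)hex-5-en-1-one | CC(C)[C@](O)(CCC(C)=C)C(=O)c1ccco1 | intermediate
11 | (2R)-1-(furan-2-yl)-5-methyl-2-(propan-2-yl)hex-5-ene-1,2-diol (both C1 epimers) | CC(C)[C@](O)(CCC(C)=C)C(O)c1ccco1 | intermediate
12 | 6-hydroxy-2-[(3R)-3-hydroxy-2,6-dimethylhept-6-en-3-yl]-2H-pyran-3(6H)-one (diastereomer mixture) | CC(C)[C@](O)(CCC(C)=C)C1OC(O)C=CC1=O | intermediate
13 | 6-acetoxy-2-[(3R)-3-hydroxy-2,6-dimethylhept-6-en-3-yl]-2H-pyran-3(6H)-one (diastereomer mixture) | CC(C)[C@](O)(CCC(C)=C)C1OC(OC(C)=O)C=CC1=O | intermediate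
14 | 2-[(3R)-3-hydroxy-2,6-dimethylhept-6-en-3-yl]pyrylium-3-olate (3-oxidopyrylium ylide) | CC(C)[C@](O)(CCC(C)=C)c1[o+]cccc1[O-] | intermediate
15 | (1R,4R,5S,9S)-5,9-epoxy-4-hydroxy-8-desmethyldauc-7-en-6-one (oxygen-bridged enone; C1 methyl anti to the bridge, isopropyl syn to it) | O=C1C=C[C@@H]2C[C@@]3(C)CC[C@@](O)(C(C)C)[C@]13O2 | intermediate
16 | (1R,4R,5S,8R,9S)-5,9-epoxy-4-hydroxydaucan-6-one (C8 methyl syn to the bridge) | O=C1C[C@@H](C)[C@@H]2C[C@@]3(C)CC[C@@](O)(C(C)C)[C@]13O2 | intermediate
17 | (1R,4R,5R,8R,9S)-4,9-dihydroxydaucan-6-one (trans ring fusion) | O=C1C[C@@H](C)[C@@H](O)C[C@@]2(C)CC[C@@](O)(C(C)C)[C@H]12 | intermediate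
18 | tris(trimethylsilyl) derivative of 17 (C4 and C9 silyl ethers, C6=C7 silyl enol ether) | C[Si](C)(C)OC1=C[C@@H](C)[C@@H](O[Si](C)(C)C)C[C@@]2(C)CC[C@@](O[Si](C)(C)C)(C(C)C)[C@H]12 | intermediate
19 | 4,9-bis(trimethylsilyl) ether of 20 | O=C1C=C(C)[C@@H](O[Si](C)(C)C)C[C@@]2(C)CC[C@@](O[Si](C)(C)C)(C(C)C)[C@H]12 | intermediate
20 | (1R,4R,5R,9S)-4,9-dihydroxydauc-7-en-6-one | O=C1C=C(C)[C@@H](O)C[C@@]2(C)CC[C@@](O)(C(C)C)[C@H]12 | intermediate
21 | N-(2-nitrobenzenesulfonyl)-N-allyl hydrazine from 20 (C9 inverted, 9R) | O=C1C=C(C)[C@H](N(N)S(=O)(=O)c3ccccc3[N+](=O)[O-])C[C@@]2(C)CC[C@@](O)(C(C)C)[C@H]12 | intermediate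
22 | allylic monoalkyl diazene at C9 | O=C1C=C(C)[C@H](N=N)C[C@@]2(C)CC[C@@](O)(C(C)C)[C@H]12 | intermediate
23 | (1R,4R,5R)-4-hydroxydauc-8-en-6-one | O=C1CC(C)=CC[C@@]2(C)CC[C@@](O)(C(C)C)[C@H]12 | intermediate
24 | (1R,4R,5S,6S)-dauc-8-ene-4,6-diol | O[C@H]1CC(C)=CC[C@@]2(C)CC[C@@](O)(C(C)C)[C@H]12 | intermediate
25 | (1R,4R,5S,6S,8R,9S)-8,9-epoxydaucane-4,6-diol | O[C@H]1C[C@@]2(C)O[C@H]2C[C@@]2(C)CC[C@@](O)(C(C)C)[C@H]12 | intermediate
26 | 4-methoxybenzoyl chloride | COc1ccc(C(Cl)=O)cc1 | starting material
27 | (1R,4R,5S,6S,8R,9S)-8,9-epoxy-4-hydroxydaucan-6-yl 4-methoxybenzoate | COc1ccc(C(=O)O[C@H]2C[C@@]3(C)O[C@H]3C[C@@]3(C)CC[C@@](O)(C(C)C)[C@H]23)cc1 | target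

**Step count and risks**

Total step count: 16. Longest linear sequence: 15 steps (steps 1 and 3–16, from acid 1); step 2 is a one-step side branch.

Steps most likely to fail:

Step 8 (key step). The process at risk is facial selectivity: if the hydrogen bond between the C4 hydroxyl and the oxido oxygen does not hold in MeCN in the presence of DBU, the tether may reach both faces of the ylide, and slow cyclisation would also let the ylide dimerise. The fallback changes the control element from hydrogen bonding to steric and stereoelectronic bias. Setting out from 13, the tertiary hydroxyl is silylated under neutral conditions with N-(trimethylsilyl)imidazole to give trimethylsilyl ether F1. DBU in MeCN then generates ylide F2, in which the isopropyl group should eclipse the ring oxygen and the silyloxy group should lie anti to the forming C1–C5 bond, and cycloaddition gives silyl ether F3. Citric acid in MeOH removes the silyl group and the route is rejoined at 15.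

Step 13. The processes at risk are slow Mitsunobu displacement at the hindered C9 carbinol, condensation of the hydrazide with the C6 ketone, and premature loss of the sulfinate before substitution. The fallback replaces the sigmatropic diazene route by a reductive elimination. Setting out from 20, acetylation of the C9 hydroxyl (Ac2O, pyridine, DMAP) gives γ-acetoxy enone F4. SmI2 in THF/MeOH at −78 °C reduces the enone, acetate is expelled from C9, and the extended samarium dienolate is protonated kinetically at C7, which returns to the route at 23.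

Step 3. The processes at risk are sluggish substitution of the unactivated homoallylic iodide by the hindered, fully substituted enolate, elimination of 5 to isoprene, and thermal decay of enolate 6. The fallback forms the same bond by conjugate addition instead of alkylation. Setting out from 3, enolate 6 is added in a Michael reaction to methyl vinyl ketone at −78 °C, again trans to the tert-butyl group, to give keto dioxolanone F5. Wittig methylenation with Ph3P=CH2 converts the ketone into the 1,1-disubstituted alkene, rejoining the route at 7.

**Further compounds**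
F1 | step 8 | 6-acetoxy-2-[(3R)-2,6-dimethyl-3-(trimethylsilyloxy)hept-6-en-3-yl]-2H-pyran-3(6H)-one | CC(C)[C@](O[Si](C)(C)C)(CCC(C)=C)C1OC(OC(C)=O)C=CC1=O
F2 | step 8 | 2-[(3R)-2,6-dimethyl-3-(trimethylsilyloxy)hept-6-en-3-yl]pyrylium-3-olate | CC(C)[C@](O[Si](C)(C)C)(CCC(C)=C)c1[o+]cccc1[O-]
F3 | step 8 | C4 trimethylsilyl ether of cycloadduct 15 | O=C1C=C[C@@H]2C[C@@]3(C)CC[C@@](O[Si](C)(C)C)(C(C)C)[C@]13O2
F4 | step 13 | C9 acetate of 20 ((1R,4R,5R,9S)-9-acetoxy-4-hydroxydauc-7-en-6-one) | O=C1C=C(C)[C@@H](OC(C)=O)C[C@@]2(C)CC[C@@](O)(C(C)C)[C@H]12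
F5 | step 3 | (2R,5R)-2-tert-butyl-5-(3-oxobutyl)-5-(propan-2-yl)-1,3-dioxolan-4-one | CC(C)[C@@]1(CCC(C)=O)O[C@@H](C(C)(C)C)OC1=O
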